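(The numbers of this flask belong to no real substance; the result is computed.)

At late times what stands in this flask is the split of the charge between self-condensation and the gas routes.

    2 substrate → self-condensation product (k1 = 6.2 M⁻¹ s⁻¹)
    gas phase ⇌ dissolved gas, rate k2*(csat - [dissolved gas]) (k2 = 0.15 s⁻¹, csat = 0.95 mM)
    substrate + dissolved gas + catalyst → catalyst + target (k3 = 1.8 × 10⁵ M⁻² s⁻¹)
    substrate + dissolved gas → uncatalysed product (k4 = 3.4 M⁻¹ s⁻¹)

substrate 10 mM; gas phase 0.95 mM (held); catalyst 1.9 mol%; time 3.0 min

- percent here means substrate units held: one self-condensation product counts as two
- two of one species on the left: rate k times its square, two consumed each time
- at the start none of the gas is dissolved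
- run time (flask): 3.0 min

* amount of target at 3.0 min, in percent of the substrate charged
* concentration of dissolved gas in solution at 1.5 min, in percent of saturation
* the change that raises the amount of target at 3.0 min, in percent of the substrate charged most ("none" if none brings more than 2 percentage points) (maple / larch / cedar / none)
* amount of target at 3.0 min, in percent of the substrate charged, after larch

As times at the charge, self-condensation has a first half-life of 8.06 s, an empty solution refills with a half-time of 4.62 s, and the catalysed step halves dissolved gas in 2.0 s. Dissolved gas is used faster than it refills, but only by a factor of 2.28, so neither step is called rate-limiting here. The handover fraction takes the uptake of an empty solution as the yardstick for the gas routes: it is the fraction of the charge at which self-condensation consumes substrate as fast as an empty solution takes up gas; here it is 33.9%. The reckoning puts target somewhat below it. Doubling the saturation or the transfer coefficient each lifts it to 47.9%, so it cannot part larch from maple, and it contains no catalyst, so it is silent on cedar.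

The forecast gives 25%, 96%, larch and 35%; its ground: “Self-condensation outruns the gas-limited route while substrate is high”.

The flask gives 24.6% target, dissolved gas at 95.2% of saturation, larch as best change and 33.6% after it. Larch gains 9 percentage points, cedar 5.9 points and maple 4.4 points, so larch and maple do part. Target and uncatalysed product together reach 27.0%, less than the handover fraction.

The flask has come to rest: at 3.00 min its substrate stands at 0.062%, far below the handover fraction. Ten times the time leaves target at 24.6%.

With 40 mM of substrate and the loading held, the same delivery gives a handover fraction of 8.47%. That neighbour flask gives 10.6% target, a little above it, and 89.1% self-condensation product.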